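**Plan**

1. Locants (elemane): ring C5–C10; oxirane C1–C2 and methyl C14 on C10; C4(=C3H2)–C15HO on C5; isobutyrate on O6; lactone C7–C11(=C13H2)–C12(=O)–O8; OH on C9. β is the ring face that carries the C10 methyl.
2. Cuts, in retrosynthetic order: oxirane → C1/C2 diol; lactone C12–O8 and both C–O bonds of the cis C8/C9 diol → C8=C9; C3 and the C15 oxygen → acetyl; C11=C13 plus the O6 ester → oxolane C6–O6–C13–C11–C7 (O6 parked on C13 as its oxa-Michael adduct); then C6–C7 and C5–C10 together by an intramolecular Diels–Alder reaction.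
3. Enabling feature: C4, O6, C11 and the C10 methyl are all cis on ring C5–C10 and C8/C9 carry a cis diol. That is the pattern of an all-endo adduct of a (Z)-alkene C5=C6 with an (E,Z)-diene C7=C8–C9=C10. O6 and C13 stand 1,4 through C7–C11, so the three-atom tether O6–C13–C11 is built from the target's own atoms.
4. Forward: chiral dioxolane (C1, C2, C10) → (Z)-enal (C8, C9, C14) → dienyl iodide (C7) → tert-butyl dienoate (C11, C12) → hydroxymethylation (C13, O6) → (Z)-β-oxy enone (C4–C6, C15) → cycloaddition closes ring C5–C10 and the oxolane together → diol, C3, ring opening with O6 acylation, C15 oxidation, lactone, oxirane.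
5. Stereochemistry: C1 from methyl (S)-glycerate acetonide; C5, C6, C7, C10 from the cycloaddition (alkene geometries, endo tether, face chosen by C1); C8, C9 from osmylation anti to the axial C10 methyl and the oxolane; C11 is transient.

Key step: step 11

Assumption: compounds 11, 12 and 15–21 are carried as mixtures of the two C11 epimers, which is harmless because C11 becomes trigonal in step 15.

**Route**

Step 1
Reactants: 1 methyl (4S)-2,2-dimethyl-1,3-dioxolane-4-carboxylate
Product: 3 (4R)-4-ethynyl-2,2-dimethyl-1,3-dioxolane, via aldehyde 2 (not isolated)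
Conditions: i-Bu2AlH, CH2Cl2, −78 °C; then MeOH, K2CO3, dimethyl (1-diazo-2-oxopropyl)phosphonate, 0 °C → rt
Reagents that add atoms: dimethyl (1-diazo-2-oxopropyl)phosphonate, CC(=O)C(=[N+]=[N-])P(=O)(OC)OC
Why: Partial reduction to the aldehyde and Ohira–Bestmann (Seyferth–Gilbert) homologation in the same flask should give the terminal alkyne (C9) without isolating the epimerisable aldehyde; C1 is not touched (S to R is a change of priority only).

Step 2
Reactants: 3 (4R)-4-ethynyl-2,2-dimethyl-1,3-dioxolane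
Product: 5 methyl 3-[(4R)-2,2-dimethyl-1,3-dioxolan-4-yl]prop-2-ynoate, via lithium acetylide 4 (not isolated)
Conditions: n-BuLi, THF, −78 °C; then ClCO2Me, −78 → 0 °C
Reagents that add atoms: methyl chloroformate, COC(=O)Cl
Why: Deprotonation of the terminal alkyne and C-acylation of the lithium acetylide with the chloroformate should give the ynoate (C8).

Step 3
Reactants: 5 methyl 3-[(4R)-2,2-dimethyl-1,3-dioxolan-4-yl]prop-2-ynoate
Product: 6 methyl (2Z)-3-[(4R)-2,2-dimethyl-1,3-dioxolan-4-yl]but-2-enoate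
Conditions: Me2CuLi (from CuI and MeLi), THF, −78 °C; AcOH quench at −78 °C
Reagents that add atoms: lithium dimethylcuprate Me2CuLi (made in the flask from CuI and MeLi), [Li+].C[Cu-]C
Why: syn-Carbocupration of the ynoate and protonation of the alkenylcopper at −78 °C with retention place the new methyl (C14) trans to the ester, so the dioxolanyl group is cis to C8, the geometry that later makes it the inside substituent of the diene terminus C10.

Step 4
Reactants: 6 methyl (2Z)-3-[(4R)-2,2-dimethyl-1,3-dioxolan-4-yl]but-2-enoate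
Product: 7 (2Z)-3-[(4R)-2,2-dimethyl-1,3-dioxolan-4-yl]but-2-en-1-ol
Conditions: i-Bu2AlH (2.2 equiv), CH2Cl2, −78 °C
Reagents that add atoms: none
Why: 1,2-Reduction of the enoate with two hydride equivalents should give the allylic alcohol with the alkene geometry intact.

Step 5
Reactants: 7 (2Z)-3-[(4R)-2,2-dimethyl-1,3-dioxolan-4-yl]but-2-en-1-ol
Product: 8 (2Z)-3-[(4R)-2,2-dimethyl-1,3-dioxolan-4-yl]but-2-enal
Conditions: MnO2, CH2Cl2, rt, dark
Reagents that add atoms: none
Why: MnO2 oxidises the allylic alcohol under neutral conditions, which avoids Z to E isomerisation of the enal.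

Step 6
Reactants: 8 (2Z)-3-[(4R)-2,2-dimethyl-1,3-dioxolan-4-yl]but-2-enal
Product: 9 (4R)-4-[(2Z,4E)-5-iodopenta-2,4-dien-2-yl]-2,2-dimethyl-1,3-dioxolane
Conditions: CrCl2, CHI3, THF, 0 °C
Reagents that add atoms: iodoform, IC(I)I
Why: Takai olefination: the gem-dichromium species from CHI3 adds to the aldehyde and eliminates to the (E)-alkenyl iodide (C7) without touching the (Z)-trisubstituted alkene.

Step 7
Reactants: 9 (4R)-4-[(2Z,4E)-5-iodopenta-2,4-dien-2-yl]-2,2-dimethyl-1,3-dioxolane
Product: 10 tert-butyl (3E,5Z)-6-[(4R)-2,2-dimethyl-1,3-dioxolan-4-yl]hepta-3,5-dienoate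
Conditions: BrZnCH2CO2t-Bu, Pd(PPh3)4 (5 mol %), THF, rt
Reagents that add atoms: (2-tert-butoxy-2-oxoethyl)zinc bromide, CC(C)(C)OC(=O)C[Zn]Br
Why: Negishi-type cross-coupling of the Reformatsky reagent with the alkenyl iodide proceeds with retention at C7=C8 and gives the β,γ-unsaturated ester (C11, C12) directly, the neutral zinc enolate leaving the skipped position unconjugated.

Step 8
Reactants: 10 tert-butyl (3E,5Z)-6-[(4R)-2,2-dimethyl-1,3-dioxolan-4-yl]hepta-3,5-dienoate
Product: 12 tert-butyl (3E,5Z)-6-[(4R)-2,2-dimethyl-1,3-dioxolan-4-yl]-2-(hydroxymethyl)hepta-3,5-dienoate (both C2 epimers), via lithium enolate 11 (not isolated)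
Conditions: LiN(i-Pr)2, THF, −78 °C; then monomeric CH2O in THF, −78 °C; AcOH
Reagents that add atoms: formaldehyde, C=O
Why: The extended lithium enolate should react with formaldehyde at its α-carbon (kinetic α-selectivity of extended enolates in aldol additions), which installs C13 and O6; C11 forms as both epimers, which is harmless.

Step 9
Reactants: 13 but-3-yn-2-one
Product: 14 (3Z)-4-iodobut-3-en-2-one
Conditions: NaI, AcOH, rt
Reagents that add atoms: sodium iodide, [Na+].[I-]
Why: Conjugate addition of iodide to the ynone in acetic acid and anti protonation (hydroiodination) should give the (Z)-β-iodo enone under kinetic control.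

Step 10
Reactants: 12 tert-butyl (3E,5Z)-6-[(4R)-2,2-dimethyl-1,3-dioxolan-4-yl]-2-(hydroxymethyl)hepta-3,5-dienoate; 14 (3Z)-4-iodobut-3-en-2-one
Product: 16 tert-butyl (3E,5Z)-6-[(4R)-2,2-dimethyl-1,3-dioxolan-4-yl]-2-({[(1Z)-3-oxobut-1-en-1-yl]oxy}methyl)hepta-3,5-dienoate (both C2 epimers), via sodium alkoxide 15 (not isolated)
Conditions: NaN(SiMe3)2, THF, −78 °C; then 14, −78 → −40 °C; pH 7 buffer
Reagents that add atoms: none
Why: Nucleophilic vinylic substitution by addition–elimination at the β-iodo enone retains the alkene configuration because the intermediate enolate expels iodide faster than it rotates, and the low temperature holds back retro-aldol loss of formaldehyde and β-elimination from the product.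

Step 11
Reactants: 16 tert-butyl (3E,5Z)-6-[(4R)-2,2-dimethyl-1,3-dioxolan-4-yl]-2-({[(1Z)-3-oxobut-1-en-1-yl]oxy}methyl)hepta-3,5-dienoate
Product: 17 tert-butyl 7-acetyl-6-[(4R)-2,2-dimethyl-1,3-dioxolan-4-yl]-6-methyl-2,3,3a,6,7,7a-hexahydro-1-benzofuran-3-carboxylate (cis-fused; O1, the C3a–C3 bond, 7-acetyl and 6-methyl on the β face, dioxolanyl α; both C3 epimers)
Conditions: PhMe (0.01 M), BHT, 130 °C, sealed tube, base-washed glass
Reagents that add atoms: none
Why: Thermal type 1 intramolecular Diels–Alder reaction of a 3-oxa-1,6,8-nonatriene: a concerted suprafacial [4+2] addition of the (Z)-β-alkoxy enone C5=C6 to the diene C7=C8–C9=C10 forms C6–C7 and C5–C10 in one event; the closest known class is the thermal cyclisation of 1,6,8-nonatrienes with a (Z)-acceptor at the dienophile terminus, which give cis-fused bicyclo[4.3.0]nonenes. Ring C5–C10 closes as the cyclohexene of the [4+2] process, and the oxolane C6–O6–C13–C11–C7 closes through C6–C7 as a cis-fused five-membered tether ring (tether endo). C5 and C6 are cis to each other because the enone is Z, and both are syn to C7–C11 and to the C10 methyl because acetyl and O6 lie endo while C11 (E alkene) and the methyl are the outside substituents of the diene termini; the quaternary C10 is therefore fixed by the C9=C10 geometry set in step 3. The absolute sense is relayed from C1: with C1–H in the bay of the s-cis diene (allylic strain), C1–C2 anti and C1–O gauche to the forming C5–C10 bond, the dienophile should add to the face that leads to the target series, and both C11 epimers should follow the same course because C11 carries only H and the ester. The step needs endo (cis-fused) over exo selectivity, secured by the Z enone whose exo mode would forfeit acetyl overlap; regiocontrol, secured by the tether; and a rate that beats the [1,5]-hydrogen shift open to the (Z)-diene, hence the low concentration, base-washed glass and lowest workable temperature.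

Step 12
Reactants: 17 tert-butyl 7-acetyl-6-[(4R)-2,2-dimethyl-1,3-dioxolan-4-yl]-6-methyl-2,3,3a,6,7,7a-hexahydro-1-benzofuran-3-carboxylate
Product: 18 tert-butyl 7-acetyl-6-[(4R)-2,2-dimethyl-1,3-dioxolan-4-yl]-4,5-dihydroxy-6-methyloctahydro-1-benzofuran-3-carboxylate (as 17, with the 4- and 5-hydroxyls, on C8 and C9, on the α face)
Conditions: OsO4 (5 mol %), NMO, acetone/H2O, rt
Reagents that add atoms: N-methylmorpholine N-oxide, C[N+]1([O-])CCOCC1; water, O
Why: Upjohn dihydroxylation of the only alkene present: OsO4 should add syn from the α face, anti to the pseudoaxial C10 methyl and to the cis-fused oxolane, which sets C8 and C9.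

Step 13
Reactants: 18 tert-butyl 7-acetyl-6-[(4R)-2,2-dimethyl-1,3-dioxolan-4-yl]-4,5-dihydroxy-6-methyloctahydro-1-benzofuran-3-carboxylate
Product: 19 4,5-O-isopropylidene acetal of 18 (acetonide across O8 and O9)
Conditions: Me2C(OMe)2, PPTS (cat.), CH2Cl2, rt
Reagents that add atoms: 2,2-dimethoxypropane, COC(C)(C)OC
Why: Acid-catalysed transacetalisation caps the cis diol as a dioxolane so that no hydroxyl is present during the enolate step; the tert-butyl ester cannot lactonise onto O8.

Step 14
Reactants: 19 4,5-O-isopropylidene acetal of 18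
Product: 20 7-(prop-1-en-2-yl) analogue of 19 (C4=C3H2 in place of C4=O)
Conditions: Cp2TiMe2, PhMe, 65 °C, dark
Reagents that add atoms: dimethyltitanocene Cp2TiMe2, C[Ti](C)(C1C=CC=C1)C1C=CC=C1
Why: Petasis methylenation (via Cp2Ti=CH2) is non-basic, so the β-alkoxy ketone neither epimerises at C5 nor expels O6, and the ketone reacts ahead of the hindered tert-butyl ester; this adds C3.

Step 15
Reactants: 20 7-(prop-1-en-2-yl) analogue of 19
Product: 23 tert-butyl 2-{4-[(4R)-2,2-dimethyl-1,3-dioxolan-4-yl]-2,2,4-trimethyl-6-[(2-methylpropanoyl)oxy]-5-(prop-1-en-2-yl)hexahydro-1,3-benzodioxol-7-yl}prop-2-enoate (elemane locants: 5β-isopropenyl, 6β-O-isobutyryl, 7β side chain, 8α,9α-acetonide, 10β-methyl), via lithium enolate 21 (not isolated), via lithium alkoxide 22 (not isolated)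
Conditions: LiN(i-Pr)2 (1.1 equiv), THF, −78 → 0 °C; then (i-PrCO)2O, −78 → 0 °C
Reagents that add atoms: isobutyric anhydride, CC(C)C(=O)OC(=O)C(C)C
Why: E1cB retro-oxa-Michael ring opening of the β-alkoxy ester enolate (the usual fate of oxolane-3-carboxylate enolates on warming) releases C11=C13 and the C6 alkoxide, which the anhydride acylates in the same flask; the tert-butyl ester is too hindered for that alkoxide to lactonise onto C12.

Step 16
Reactants: 23 tert-butyl 2-{4-[(4R)-2,2-dimethyl-1,3-dioxolan-4-yl]-2,2,4-trimethyl-6-[(2-methylpropanoyl)oxy]-5-(prop-1-en-2-yl)hexahydro-1,3-benzodioxol-7-yl}prop-2-enoate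
Product: 24 5-(3-oxoprop-1-en-2-yl) analogue of 23 (C4(=C3H2)–C15HO on C5)
Conditions: SeO2, pyridine, 1,4-dioxane, 70 °C
Reagents that add atoms: selenium dioxide, O=[Se]=O
Why: Riley oxidation: ene reaction of SeO2 at the 1,1-disubstituted alkene and [2,3]-shift oxidise the isopropenyl methyl to the aldehyde (C15), while the electron-poor acrylate alkene stays untouched.

Step 17
Reactants: 24 5-(3-oxoprop-1-en-2-yl) analogue of 23
Product: 26 1,2-diol of the target (the target with a (1R)-1,2-dihydroxyethyl group on C10 in place of the oxirane), via tetraol acid 25 (not isolated)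
Conditions: TFA/H2O (9:1), CH2Cl2, 0 °C → rt
Reagents that add atoms: none
Why: Aqueous TFA removes the tert-butyl group and both acetonides, and the liberated acid should close onto the equatorial C8 hydroxyl as the trans-fused γ-lactone, the C9 hydroxyl being unable to reach C12.

Step 18
Reactants: 26 1,2-diol of the target
Product: 27 CNP0496100.1 (target)
Conditions: PPh3, DIAD (betaine pre-formed), THF, 0 → 40 °C
Reagents that add atoms: none
Why: Mitsunobu cyclodehydration: the vicinal diol forms a five-membered dioxaphosphorane that collapses by displacement of Ph3P=O from the primary carbon C2 by O1, so C1 keeps its configuration and the isolated, hindered C9 hydroxyl should not be engaged.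

**Compound list**

1 | methyl (4S)-2,2-dimethyl-1,3-dioxolane-4-carboxylate | COC(=O)[C@@H]1COC(C)(C)O1 | starting material
2 | (4S)-2,2-dimethyl-1,3-dioxolane-4-carbaldehyde | O=C[C@@H]1COC(C)(C)O1 | intermediate
3 | (4R)-4-ethynyl-2,2-dimethyl-1,3-dioxolane | C#C[C@@H]1COC(C)(C)O1 | intermediate
4 | lithium acetylide of 3 | [Li]C#C[C@@H]1COC(C)(C)O1 | intermediate
5 | methyl 3-[(4R)-2,2-dimethyl-1,3-dioxolan-4-yl]prop-2-ynoate | COC(=O)C#C[C@@H]1COC(C)(C)O1 | intermediate
6 | methyl (2Z)-3-[(4R)-2,2-dimethyl-1,3-dioxolan-4-yl]but-2-enoate | COC(=O)/C=C(/C)[C@@H]1COC(C)(C)O1 | intermediate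
7 | (2Z)-3-[(4R)-2,2-dimethyl-1,3-dioxolan-4-yl]but-2-en-1-ol | OC/C=C(/C)[C@@H]1COC(C)(C)O1 | intermediate
8 | (2Z)-3-[(4R)-2,2-dimethyl-1,3-dioxolan-4-yl]but-2-enal | O=C/C=C(/C)[C@@H]1COC(C)(C)O1 | intermediate
9 | (4R)-4-[(2Z,4E)-5-iodopenta-2,4-dien-2-yl]-2,2-dimethyl-1,3-dioxolane | I/C=C/C=C(/C)[C@@H]1COC(C)(C)O1 | intermediate
10 | tert-butyl (3E,5Z)-6-[(4R)-2,2-dimethyl-1,3-dioxolan-4-yl]hepta-3,5-dienoate | CC(C)(C)OC(=O)C/C=C/C=C(/C)[C@@H]1COC(C)(C)O1 | intermediate
11 | lithium enolate of 10 | CC(C)(C)OC(O[Li])=C/C=C/C=C(/C)[C@@H]1COC(C)(C)O1 | intermediate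
12 | tert-butyl (3E,5Z)-6-[(4R)-2,2-dimethyl-1,3-dioxolan-4-yl]-2-(hydroxymethyl)hepta-3,5-dienoate (C2 epimers) | CC(C)(C)OC(=O)C(CO)/C=C/C=C(/C)[C@@H]1COC(C)(C)O1 | intermediate
13 | but-3-yn-2-one | CC(=O)C#C | starting material
14 | (3Z)-4-iodobut-3-en-2-one | CC(=O)/C=C\I | intermediate
15 | sodium alkoxide of 12 | CC(C)(C)OC(=O)C(C[O-])/C=C/C=C(/C)[C@@H]1COC(C)(C)O1.[Na+] | intermediate
16 | tert-butyl (3E,5Z)-6-[(4R)-2,2-dimethyl-1,3-dioxolan-4-yl]-2-({[(1Z)-3-oxobut-1-en-1-yl]oxy}methyl)hepta-3,5-dienoate (C2 epimers) | CC(=O)/C=C\OCC(C(=O)OC(C)(C)C)/C=C/C=C(/C)[C@@H]1COC(C)(C)O1 | intermediate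
17 | tert-butyl 7-acetyl-6-[(4R)-2,2-dimethyl-1,3-dioxolan-4-yl]-6-methyl-2,3,3a,6,7,7a-hexahydro-1-benzofuran-3-carboxylate (cis-fused, C3 epimers) | CC(=O)[C@@H]1[C@@H]2OCC(C(=O)OC(C)(C)C)[C@@H]2C=C[C@@]1(C)[C@@H]3COC(C)(C)O3 | intermediate
18 | tert-butyl 7-acetyl-6-[(4R)-2,2-dimethyl-1,3-dioxolan-4-yl]-4,5-dihydroxy-6-methyloctahydro-1-benzofuran-3-carboxylate (4α,5α-diol) | CC(=O)[C@@H]1[C@@H]2OCC(C(=O)OC(C)(C)C)[C@@H]2[C@@H](O)[C@@H](O)[C@@]1(C)[C@@H]3COC(C)(C)O3 | intermediate
19 | 4,5-O-isopropylidene acetal of 18 | CC(=O)[C@@H]1[C@@H]2OCC(C(=O)OC(C)(C)C)[C@@H]2[C@H]3OC(C)(C)O[C@H]3[C@@]1(C)[C@@H]4COC(C)(C)O4 | intermediate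
20 | 7-(prop-1-en-2-yl) analogue of 19 | CC(=C)[C@@H]1[C@@H]2OCC(C(=O)OC(C)(C)C)[C@@H]2[C@H]3OC(C)(C)O[C@H]3[C@@]1(C)[C@@H]4COC(C)(C)O4 | intermediate
21 | lithium enolate of 20 | CC(=C)[C@@H]1[C@@H]2OCC(=C(O[Li])OC(C)(C)C)[C@@H]2[C@H]3OC(C)(C)O[C@H]3[C@@]1(C)[C@@H]4COC(C)(C)O4 | intermediate
22 | lithium C6-alkoxide of the ring-opened tert-butyl acrylate | C=C(C(=O)OC(C)(C)C)[C@H]1[C@@H](O[Li])[C@@H](C(C)=C)[C@](C)([C@@H]2COC(C)(C)O2)[C@@H]3OC(C)(C)O[C@H]13 | intermediate
23 | tert-butyl 2-{4-[(4R)-2,2-dimethyl-1,3-dioxolan-4-yl]-2,2,4-trimethyl-6-[(2-methylpropanoyl)oxy]-5-(prop-1-en-2-yl)hexahydro-1,3-benzodioxol-7-yl}prop-2-enoate | C=C(C(=O)OC(C)(C)C)[C@H]1[C@@H](OC(=O)C(C)C)[C@@H](C(C)=C)[C@](C)([C@@H]2COC(C)(C)O2)[C@@H]3OC(C)(C)O[C@H]13 | intermediate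
24 | 5-(3-oxoprop-1-en-2-yl) analogue of 23 | C=C(C(=O)OC(C)(C)C)[C@H]1[C@@H](OC(=O)C(C)C)[C@@H](C(=C)C=O)[C@](C)([C@@H]2COC(C)(C)O2)[C@@H]3OC(C)(C)O[C@H]13 | intermediate
25 | tetraol acid (24 without tert-butyl group and acetonides) | C=C(C(=O)O)[C@H]1[C@@H](OC(=O)C(C)C)[C@@H](C(=C)C=O)[C@](C)([C@@H](O)CO)[C@H](O)[C@@H]1O | intermediate
26 | 1,2-diol of the target ((1R)-1,2-dihydroxyethyl on C10) | C=C1C(=O)O[C@@H]2[C@@H]1[C@@H](OC(=O)C(C)C)[C@@H](C(=C)C=O)[C@](C)([C@@H](O)CO)[C@@H]2O | intermediate
27 | CNP0496100.1 | C=C1C(=O)O[C@@H]2[C@@H]1[C@@H](OC(=O)C(C)C)[C@@H](C(=C)C=O)[C@](C)([C@@H]1CO1)[C@@H]2O | target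

**Step count and risks**

Total steps: 18. Longest linear sequence: 17 (steps 1–8 and 10–18; step 9 is a one-step branch).

Steps most likely to fail:

1. Step 11. The inside dioxolanyl group hinders the s-cis diene, so the cycloaddition may be slow enough for the [1,5]-hydrogen shift from C1–H of the (Z)-diene to compete. Trace acid may isomerise the (Z)-enol ether to E, which would divert the reaction to trans-fused adducts. Face selection by C1 may be weak, or may be overridden in one C11 epimer. Fallback, from 12 and 13, back at 17: a bimolecular Diels–Alder reaction of 12 with but-3-yn-2-one 13 (PhMe, 90 °C, BHT) should give the cyclohexa-1,4-diene tert-butyl 2-{3-acetyl-4-[(4R)-2,2-dimethyl-1,3-dioxolan-4-yl]-4-methylcyclohexa-2,5-dien-1-yl}-3-hydroxypropanoate F1. The acetyl-bearing alkyne carbon joins the gem-disubstituted terminus C10 and the terminal carbon joins C7, with C7 and C10 cis by suprafacial addition. Catalytic DBU (CH2Cl2, 0 °C) then adds the C13 hydroxyl to C6 of the dienone from the β face (5-exo-trig oxa-Michael) and protonates C5 to the equatorial acetyl, which gives 17.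

2. Step 15. The breaking C13–O6 bond lies close to the plane of the enolate (the reverse of a 5-endo-trig closure), so ring opening may be slow enough for the enolate to decompose on warming, or the liberated alkoxide may be acylated incompletely. Fallback, from 20, back at 23: the enolate is formed and brominated at −78 °C (LiN(i-Pr)2; CBr4) to the C11 α-bromo ester of 20 F2. Activated zinc (THF, 50 °C; AcOH work-up) then effects a Boord-type reductive β-elimination through the zinc enolate, whose non-basic medium allows heating, to the C6 alcohol tert-butyl 2-{4-[(4R)-2,2-dimethyl-1,3-dioxolan-4-yl]-6-hydroxy-2,2,4-trimethyl-5-(prop-1-en-2-yl)hexahydro-1,3-benzodioxol-7-yl}prop-2-enoate F3. Isobutyryl chloride, pyridine and DMAP then give 23.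

3. Step 18. The C9 hydroxyl may attack the activated C2 and close a five-membered ether instead of the oxirane, and the phosphine or the phosphine–azodicarboxylate betaine may add to the enal or the α-methylene lactone. Fallback, from 26, back at 27: tin-mediated primary-selective sulfonylation (TsCl, Et3N, Bu2SnO cat., CH2Cl2, 0 °C) gives the C2 tosylate of 26 F4, and DBU (CH2Cl2, 0 °C) closes the oxirane by 3-exo displacement from the adjacent O1, which gives 27 without a phosphine.

Further compounds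
F1 | step 11 | tert-butyl 2-{3-acetyl-4-[(4R)-2,2-dimethyl-1,3-dioxolan-4-yl]-4-methylcyclohexa-2,5-dien-1-yl}-3-hydroxypropanoate (side chain and 4-methyl cis; C2 epimers) | CC(=O)C1=C[C@H](C(CO)C(=O)OC(C)(C)C)C=C[C@@]1(C)[C@@H]2COC(C)(C)O2
F2 | step 15 | C11 α-bromo ester of 20 (3-bromo-1-benzofuran-3-carboxylate) | CC(=C)[C@@H]1[C@@H]2OCC(Br)(C(=O)OC(C)(C)C)[C@@H]2[C@H]3OC(C)(C)O[C@H]3[C@@]1(C)[C@@H]4COC(C)(C)O4
F3 | step 15 | tert-butyl 2-{4-[(4R)-2,2-dimethyl-1,3-dioxolan-4-yl]-6-hydroxy-2,2,4-trimethyl-5-(prop-1-en-2-yl)hexahydro-1,3-benzodioxol-7-yl}prop-2-enoate | C=C(C(=O)OC(C)(C)C)[C@H]1[C@@H](O)[C@@H](C(C)=C)[C@](C)([C@@H]2COC(C)(C)O2)[C@@H]3OC(C)(C)O[C@H]13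
F4 | step 18 | C2 p-toluenesulfonate of 26 | C=C1C(=O)O[C@@H]2[C@@H]1[C@@H](OC(=O)C(C)C)[C@@H](C(=C)C=O)[C@](C)([C@@H](O)COS(=O)(=O)c1ccc(C)cc1)[C@@H]2O
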